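The data stem from a simulated flask for an exercise; noise was put on by code.

The reading is wanted at 2.0 min, later than the last reading of either run at 80.0 s, so the flask must be reached by extrapolation.

| flask | D | J | remark | time |
|---|---|---|---|---|
| grey | 0.67 M | 1.3 M | run made earlier |  |
| teal | 1.5 M | 1.3 M | run made earlier |  |
| flask | 1.0 M | 1.30 M |  | 2.0 min |

| run | time / s | D / % | X / % |
|---|---|---|---|
| grey | 12.0 | 95.9 | 1.1 |
| grey | 25.0 | 93.0 | 2.2 |
| grey | 40.0 | 89.3 | 2.4 |
| grey | 50.0 | 87.3 | 1.7 |
| grey | 60.0 | 84.6 | 2.8 |
| grey | 80.0 | 79.9 | 2.2 |
| teal | 10.0 | 98.3 | 0.2 |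
| teal | 15.0 | 98.5 | 0.8 |
| teal | 25.0 | 96.6 | 0.7 |
| teal | 40.0 | 94.9 | 0.9 |
| teal | 60.0 | 93.6 | 0.8 |
| teal | 80.0 | 91.4 | 0.6 |

(scatter of a reading: 0.3 percentage points)

- how much D there is at 2.0 min, in percent of the D charged (only what is still solid)
- how much X there is at 2.0 min, in percent of the D charged
- how much G there is at 2.0 min, in percent of the D charged

- given per volume of solution although it is solid: D
- the numbers in the tables scatter with a standard deviation of 0.3 percentage points
- at the start none of D is in solution
- a reading or a percentage of G counts all its forms, free or not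

Counted in molar terms, the grey run has lost 0.135 M of solid by its last reading and the teal run 0.129 M, though the teal run was charged about twice the solid. Loss that ignores the loading behaves like a constant-flow source, and a line from the origin gives 80.2 % of D in the flask. But by its first reading the grey run has lost 27.5 mM, more than the 19.8 mM on that line, which suggests an early head start. The better measure is the drain, the molar amount of solid lost per second after the head start, taken as the slope from first to last reading: 1.58 mM s⁻¹ in the grey run and 1.48 mM s⁻¹ in the teal run, so 1.53 mM s⁻¹. Back at the first readings, the head start comes to 9.68 mM, and this reckoning then puts the flask at 80.7 % of D.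

J might slow the drain, since each G takes two. Yet the grey slope reads 1.58 mM s⁻¹ early and 1.57 mM s⁻¹ late. At this drain J, the limiting reagent at two per D, is reckoned to last 7.09 min, less than the 10.9 min reckoned for the solid; that time is the crossing at which the drain has to give way to J, and the reading comes before it.

The late X readings of the two runs average 0.0132 M. Taking that level for X in the flask and the head start as dissolved D, the reckoning leaves 17.0 % of G.

The forecast, holding that “D reacts from a saturated solution (zero order in solid)”, gives 80.5 % of D, 1.4 % of X and 17.4 % of G.

The flask gives 80.7 % of D, 1.69 % of X and 16.0 % of G.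

    L + J → X (k = 0.310 M⁻¹ s⁻¹)
    J + X → G (k = 0.280 M⁻¹ s⁻¹)
    J ⇌ Z (K = 2.10, k = 0.160 s⁻¹)
    D ⇌ L, rate k4*(cs4 - [L]) while solid is left; crystals form when [L] > cs4 (solubility = 35.0 mM, k = 0.0740 s⁻¹)
    J + G ⇌ Q, settled at all times (K = 0.760 M⁻¹)

Net of the head start, this flask lost solid at 1.53 mM s⁻¹ on average, against the drain of 1.53 mM s⁻¹, and at 2.0 min it holds 0.641 M of Z and 22.5 % of its J free. Read at 5.0 min, still before the reckoned crossing at 7.09 min, the same flask should hold 53.2 % of D by the drain. It holds 58.4 %, with the loss after 2.0 min averaging 1.24 mM s⁻¹ and 11.8 % of its J free.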